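**Plan**

- Retrosynthesis: after removal of all benzyl groups, the ester C–O bond between the ring B carbonyl and C4 of ring C is cut by a retro-Baeyer–Villiger step to a ring B–C(=O)–ring C benzophenone. The ring A–ring B ester is then cut by acylation, and the ketone's aryl–carbonyl bond by addition of a ring C aryl-metal to a ring B aldehyde. (Ring A is the terminal galloyl group, ring B the central one, ring C the benzoic acid ring.)
- Enabling feature: in ring C the ester oxygen sits on C4 between the oxygenated C3 and C5. A carbon substituent placed on that C4 therefore hangs on a 2,6-dialkoxyaryl group, which is easy to metalate from the C4 bromide and is the better migrating group in a peracid oxidation.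
- Forward order: ring C bromide 2 and ring B aldehyde 5 are joined to carbinol 7 and oxidised to ketone 8; the ring B 4-OH is freed and acylated with ring A chloride 11; oxygen insertion then gives the fully benzylated trimer 13, and one hydrogenolysis gives the target.
- No ring is formed; all three benzene rings are purchased.
- Stereochemistry: the target has no stereocenter; the only one on the way (racemic carbinol 7) is removed by oxidation in step 5.

Key step: step 9

Assumption: the carboxyl group of ring C can be carried as its benzyl ester through the metalation, because iPrMgCl·LiCl should exchange a bromide activated by a para ester and two ortho ether oxygens at −15 °C, where attack on the ester is slow.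

**Route**

Step 1
Reactants: 1 4-bromo-3,5-dihydroxybenzoic acid
Product: 2 benzyl 3,5-bis(benzyloxy)-4-bromobenzoate
Conditions: BnBr, K2CO3, DMF, 60 °C
Reagents that add atoms: benzyl bromide, BrCc1ccccc1
Why: Exhaustive Williamson O-alkylation should benzylate both phenols and the carboxylate in one pot while the aryl bromide stays inert.

Step 2
Reactants: 3 3,4,5-trihydroxybenzaldehyde
Product: 4 4-(allyloxy)-3,5-dihydroxybenzaldehyde
Conditions: allyl bromide (1.1 equiv), NaHCO3, DMF, 40 °C, argon
Reagents that add atoms: allyl bromide, C=CCBr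
Why: Regioselective Williamson etherification, since the 4-OH para to the formyl group is by far the most acidic phenol and the weak base NaHCO3 should ionise only it, as in the known 4-O-alkylation of 3,4-dihydroxybenzaldehyde and of gallates.

Step 3
Reactants: 4 4-(allyloxy)-3,5-dihydroxybenzaldehyde
Product: 5 4-(allyloxy)-3,5-bis(benzyloxy)benzaldehyde
Conditions: BnBr, K2CO3, DMF, rt
Reagents that add atoms: benzyl bromide, BrCc1ccccc1
Why: Williamson etherification of the two remaining phenols, which leaves the ring B 4-oxygen as the only one bearing a group removable beside benzyl ethers.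

Step 4
Reactants: 2 benzyl 3,5-bis(benzyloxy)-4-bromobenzoate; 5 4-(allyloxy)-3,5-bis(benzyloxy)benzaldehyde
Product: 7 benzyl 4-{[4-(allyloxy)-3,5-bis(benzyloxy)phenyl](hydroxy)methyl}-3,5-bis(benzyloxy)benzoate (racemic), via arylmagnesium chloride 6 (not isolated)
Conditions: iPrMgCl·LiCl (slightly less than 2), THF, −15 °C; then 5, −15 → 0 °C; aq. NH4Cl
Reagents that add atoms: none
Why: Bromine–magnesium exchange with iPrMgCl·LiCl followed by Grignard addition to the aldehyde should join ring C to the ring B carbon without touching the benzyl ester, and the new carbinol stereocenter is formed without control (racemic) because it is erased in step 5.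

Step 5
Reactants: 7 benzyl 4-{[4-(allyloxy)-3,5-bis(benzyloxy)phenyl](hydroxy)methyl}-3,5-bis(benzyloxy)benzoate
Product: 8 benzyl 4-[4-(allyloxy)-3,5-bis(benzyloxy)benzoyl]-3,5-bis(benzyloxy)benzoate
Conditions: Dess–Martin periodinane, CH2Cl2, rt
Reagents that add atoms: none
Why: Dess–Martin oxidation of a secondary, doubly benzylic alcohol to the diaryl ketone is reliable even for hindered carbinols and spares the allyl ether, benzyl ethers and benzyl ester.

Step 6
Reactants: 8 benzyl 4-[4-(allyloxy)-3,5-bis(benzyloxy)benzoyl]-3,5-bis(benzyloxy)benzoate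
Product: 9 benzyl 3,5-bis(benzyloxy)-4-[3,5-bis(benzyloxy)-4-hydroxybenzoyl]benzoate
Conditions: Pd(PPh3)4 (cat.), morpholine, THF, rt
Reagents that add atoms: none
Why: Tsuji–Trost-type deallylation, in which zerovalent palladium ionises the aryl allyl ether (the para-aroyl phenoxide is a good leaving group) and morpholine traps the allyl fragment, leaving benzyl ethers and the benzyl ester untouched.

Step 7
Reactants: 10 3,4,5-tris(benzyloxy)benzoic acid
Product: 11 3,4,5-tris(benzyloxy)benzoyl chloride
Conditions: (COCl)2, DMF (cat.), CH2Cl2, 0 °C → rt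
Reagents that add atoms: oxalyl chloride, O=C(Cl)C(=O)Cl
Why: Acid chloride formation under Vilsmeier-type catalysis by DMF is standard for benzyl-protected gallic acids.

Step 8
Reactants: 9 benzyl 3,5-bis(benzyloxy)-4-[3,5-bis(benzyloxy)-4-hydroxybenzoyl]benzoate; 11 3,4,5-tris(benzyloxy)benzoyl chloride
Product: 12 benzyl 3,5-bis(benzyloxy)-4-{3,5-bis(benzyloxy)-4-[3,4,5-tris(benzyloxy)benzoyloxy]benzoyl}benzoate
Conditions: Et3N, DMAP (cat.), CH2Cl2, 0 °C → rt
Reagents that add atoms: none
Why: DMAP-catalysed acylation of a phenol by an acid chloride, the same way the flanked 4-OH of 3,5-di-O-benzyl gallates is acylated in para-depside synthesis.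

Step 9
Reactants: 12 benzyl 3,5-bis(benzyloxy)-4-{3,5-bis(benzyloxy)-4-[3,4,5-tris(benzyloxy)benzoyloxy]benzoyl}benzoate
Product: 13 benzyl 3,5-bis(benzyloxy)-4-({3,5-bis(benzyloxy)-4-[3,4,5-tris(benzyloxy)benzoyloxy]benzoyl}oxy)benzoate
Conditions: mCPBA, TFA, CH2Cl2, 0 °C → rt, dark
Reagents that add atoms: 3-chloroperbenzoic acid (mCPBA), O=C(OO)c1cccc(Cl)c1
Why: Baeyer–Villiger oxidation, in which the acid-activated ketone takes up the peracid to give the Criegee adduct and the ring C aryl group shifts from carbon to the proximal peroxide oxygen as 3-chlorobenzoate leaves, forming the C4(ring C)–O and O–C(acyl) bonds in one event. The closest known reaction type is the peracid oxidation of unsymmetrical polyalkoxybenzophenones to aryl benzoates, where the aryl group better able to carry positive charge migrates. No ring is closed and no stereocenter is created. The step needs migration of ring C and not of ring B: ring C carries two benzyloxy groups ortho to the migrating carbon, which stabilise the bridged cationic transition state by resonance and should outweigh its para ester, whereas ring B has its ethers only in meta positions and a weakly donating para acyloxy group. The two ortho substituents also twist ring C out of conjugation with the carbonyl, so its migration relieves strain while ring B stays conjugated with the new ester carbonyl. TFA can be used as promoter because 12 holds only benzyl ethers, a benzyl ester and an aryl ester.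

Step 10
Reactants: 13 benzyl 3,5-bis(benzyloxy)-4-({3,5-bis(benzyloxy)-4-[3,4,5-tris(benzyloxy)benzoyloxy]benzoyl}oxy)benzoate
Product: 14 3,5-dihydroxy-4-{[3,5-dihydroxy-4-(3,4,5-trihydroxybenzoyloxy)benzoyl]oxy}benzoic acid
Conditions: H2 (1 atm), 10% Pd/C, THF, rt
Reagents that add atoms: none
Why: Catalytic hydrogenolysis should cleave the seven benzyl ethers and the benzyl ester together, while the two aryl esters are inert and the neutral aprotic solvent avoids acyl migration or transesterification.

**Compound list**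

1 | 4-bromo-3,5-dihydroxybenzoic acid | O=C(O)c1cc(O)c(Br)c(O)c1 | starting material
2 | benzyl 3,5-bis(benzyloxy)-4-bromobenzoate | O=C(OCc1ccccc1)c1cc(OCc2ccccc2)c(Br)c(OCc2ccccc2)c1 | intermediate
3 | 3,4,5-trihydroxybenzaldehyde | O=Cc1cc(O)c(O)c(O)c1 | starting material
4 | 4-(allyloxy)-3,5-dihydroxybenzaldehyde | C=CCOc1c(O)cc(C=O)cc1O | intermediate
5 | 4-(allyloxy)-3,5-bis(benzyloxy)benzaldehyde | C=CCOc1c(OCc2ccccc2)cc(C=O)cc1OCc1ccccc1 | intermediate
6 | [2,6-bis(benzyloxy)-4-(benzyloxycarbonyl)phenyl]magnesium chloride (LiCl complex, formed in the flask, not isolated) | O=C(OCc1ccccc1)c1cc(OCc2ccccc2)c([Mg]Cl)c(OCc2ccccc2)c1 | intermediate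
7 | benzyl 4-{[4-(allyloxy)-3,5-bis(benzyloxy)phenyl](hydroxy)methyl}-3,5-bis(benzyloxy)benzoate (racemic) | O=C(OCc1ccccc1)c1cc(OCc2ccccc2)c(C(O)c2cc(OCc3ccccc3)c(OCC=C)c(OCc3ccccc3)c2)c(OCc2ccccc2)c1 | intermediate
8 | benzyl 4-[4-(allyloxy)-3,5-bis(benzyloxy)benzoyl]-3,5-bis(benzyloxy)benzoate | O=C(OCc1ccccc1)c1cc(OCc2ccccc2)c(C(=O)c2cc(OCc3ccccc3)c(OCC=C)c(OCc3ccccc3)c2)c(OCc2ccccc2)c1 | intermediate
9 | benzyl 3,5-bis(benzyloxy)-4-[3,5-bis(benzyloxy)-4-hydroxybenzoyl]benzoate | O=C(OCc1ccccc1)c1cc(OCc2ccccc2)c(C(=O)c2cc(OCc3ccccc3)c(O)c(OCc3ccccc3)c2)c(OCc2ccccc2)c1 | intermediate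
10 | 3,4,5-tris(benzyloxy)benzoic acid | O=C(O)c1cc(OCc2ccccc2)c(OCc2ccccc2)c(OCc2ccccc2)c1 | starting material
11 | 3,4,5-tris(benzyloxy)benzoyl chloride | O=C(Cl)c1cc(OCc2ccccc2)c(OCc2ccccc2)c(OCc2ccccc2)c1 | intermediate
12 | benzyl 3,5-bis(benzyloxy)-4-{3,5-bis(benzyloxy)-4-[3,4,5-tris(benzyloxy)benzoyloxy]benzoyl}benzoate | O=C(OCc1ccccc1)c1cc(OCc2ccccc2)c(C(=O)c2cc(OCc3ccccc3)c(OC(=O)c3cc(OCc4ccccc4)c(OCc4ccccc4)c(OCc4ccccc4)c3)c(OCc3ccccc3)c2)c(OCc2ccccc2)c1 | intermediate
13 | benzyl 3,5-bis(benzyloxy)-4-({3,5-bis(benzyloxy)-4-[3,4,5-tris(benzyloxy)benzoyloxy]benzoyl}oxy)benzoate | O=C(OCc1ccccc1)c1cc(OCc2ccccc2)c(OC(=O)c2cc(OCc3ccccc3)c(OC(=O)c3cc(OCc4ccccc4)c(OCc4ccccc4)c(OCc4ccccc4)c3)c(OCc3ccccc3)c2)c(OCc2ccccc2)c1 | intermediate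
14 | 3,5-dihydroxy-4-{[3,5-dihydroxy-4-(3,4,5-trihydroxybenzoyloxy)benzoyl]oxy}benzoic acid | O=C(O)c1cc(O)c(OC(=O)c2cc(O)c(OC(=O)c3cc(O)c(O)c(O)c3)c(O)c2)c(O)c1 | target

**Step count and risks**

Total step count: 10. Longest linear sequence: 8 steps (steps 2, 3, 4, 5, 6, 8, 9, 10, from 3 to 14).

Steps most likely to fail:

1. Step 9. The peracid may add too slowly to the hindered, twisted carbonyl, so that migration of the ring B aryl group or oxidative attack on the benzyloxy-substituted rings competes with the desired shift of ring C. The fallback builds the ring C C4–O bond by acylation instead of oxygen insertion; it sets out from 5, uses 11, and comes back at 13. Pinnick oxidation of 5 (NaClO2, NaH2PO4, 2-methyl-2-butene, t-BuOH/H2O) would give 4-(allyloxy)-3,5-bis(benzyloxy)benzoic acid F1. Part of it would be esterified (BnBr, K2CO3, DMF) to benzyl 4-(allyloxy)-3,5-bis(benzyloxy)benzoate F2 and deallylated (Pd(PPh3)4, morpholine, THF) to benzyl 3,5-bis(benzyloxy)-4-hydroxybenzoate F3. Steglich coupling of F1 with F3 (EDC·HCl, DMAP, CH2Cl2) would give benzyl 4-{[4-(allyloxy)-3,5-bis(benzyloxy)benzoyl]oxy}-3,5-bis(benzyloxy)benzoate F4. A second deallylation would give benzyl 3,5-bis(benzyloxy)-4-{[3,5-bis(benzyloxy)-4-hydroxybenzoyl]oxy}benzoate F5, and acylation with 11 (Et3N, DMAP, CH2Cl2) would return to 13.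

2. Step 4. Exchange at the doubly flanked C–Br bond may be slow, which would let iPrMgCl attack the benzyl ester or later the aldehyde, or the deactivated, hindered arylmagnesium may add sluggishly. The fallback lets the carboxylate protect itself as its lithium salt and uses an aryllithium; it sets out from 2 and comes back at 7. Saponification of 2 (LiOH, THF/MeOH/H2O, then acid) would give 3,5-bis(benzyloxy)-4-bromobenzoic acid F6. Treatment with n-BuLi (2.1 equiv, THF, −78 °C) would deprotonate the acid and exchange the bromine to give lithium 3,5-bis(benzyloxy)-4-lithiobenzoate F7. Addition of 5 and acidic work-up would give 4-{[4-(allyloxy)-3,5-bis(benzyloxy)phenyl](hydroxy)methyl}-3,5-bis(benzyloxy)benzoic acid F8, and carboxylate alkylation (BnBr, KHCO3, DMF) would return to 7.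

3. Step 2. Regiocontrol may be lost through over-allylation or alkylation at a meta hydroxyl, and the pyrogallol unit may be oxidised by air under base. The fallback reverses the logic by protecting all three oxygens and then unmasking the central one; it sets out from 3 and comes back at 5. Perbenzylation of 3 (BnBr, K2CO3, DMF) would give 3,4,5-tris(benzyloxy)benzaldehyde F9. Lewis-acid cleavage of the central, out-of-plane 4-O-benzyl ether (MgBr2·OEt2, toluene/Et2O, heat), the established selectivity for 1,2,3-trialkoxyarenes bearing a para carbonyl group, would give 3,5-bis(benzyloxy)-4-hydroxybenzaldehyde F10, and allylation (allyl bromide, K2CO3, DMF) would return to 5.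

Further compounds
F1 | step 9 | 4-(allyloxy)-3,5-bis(benzyloxy)benzoic acid | C=CCOc1c(OCc2ccccc2)cc(C(=O)O)cc1OCc1ccccc1
F2 | step 9 | benzyl 4-(allyloxy)-3,5-bis(benzyloxy)benzoate | C=CCOc1c(OCc2ccccc2)cc(C(=O)OCc2ccccc2)cc1OCc1ccccc1
F3 | step 9 | benzyl 3,5-bis(benzyloxy)-4-hydroxybenzoate | O=C(OCc1ccccc1)c1cc(OCc2ccccc2)c(O)c(OCc2ccccc2)c1
F4 | step 9 | benzyl 4-{[4-(allyloxy)-3,5-bis(benzyloxy)benzoyl]oxy}-3,5-bis(benzyloxy)benzoate | O=C(OCc1ccccc1)c1cc(OCc2ccccc2)c(OC(=O)c2cc(OCc3ccccc3)c(OCC=C)c(OCc3ccccc3)c2)c(OCc2ccccc2)c1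
F5 | step 9 | benzyl 3,5-bis(benzyloxy)-4-{[3,5-bis(benzyloxy)-4-hydroxybenzoyl]oxy}benzoate | O=C(OCc1ccccc1)c1cc(OCc2ccccc2)c(OC(=O)c2cc(OCc3ccccc3)c(O)c(OCc3ccccc3)c2)c(OCc2ccccc2)c1
F6 | step 4 | 3,5-bis(benzyloxy)-4-bromobenzoic acid | O=C(O)c1cc(OCc2ccccc2)c(Br)c(OCc2ccccc2)c1
F7 | step 4 | lithium 3,5-bis(benzyloxy)-4-lithiobenzoate | [Li+].[O-]C(=O)c1cc(OCc2ccccc2)c([Li])c(OCc2ccccc2)c1
F8 | step 4 | 4-{[4-(allyloxy)-3,5-bis(benzyloxy)phenyl](hydroxy)methyl}-3,5-bis(benzyloxy)benzoic acid (racemic) | O=C(O)c1cc(OCc2ccccc2)c(C(O)c2cc(OCc3ccccc3)c(OCC=C)c(OCc3ccccc3)c2)c(OCc2ccccc2)c1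
F9 | step 2 | 3,4,5-tris(benzyloxy)benzaldehyde | O=Cc1cc(OCc2ccccc2)c(OCc2ccccc2)c(OCc2ccccc2)c1
F10 | step 2 | 3,5-bis(benzyloxy)-4-hydroxybenzaldehyde | O=Cc1cc(OCc2ccccc2)c(O)c(OCc2ccccc2)c1
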